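The runs are calculated for an exercise, and the scatter is random.

If each step takes one molecule at a time (first order), the charge scales all amounts alike. The share of target in target plus isomer at a fixed time should then carry over from one charge to another.

| flask | starting material | remark | time |
|---|---|---|---|
| south-west | 0.14 M | run made earlier |  |
| east | 0.22 M | run made earlier |  |
| flask | 0.10 M |  | 2.5 h |

| run | time / h | target / % | isomer of the product / % |
|---|---|---|---|
| south-west | 0.200 | 28.6 | 14.2 |
| south-west | 0.667 | 18.6 | 39.9 |
| south-west | 1.00 | 15.6 | 50.4 |
| south-west | 1.50 | 11.6 | 59.6 |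
| south-west | 2.50 | 6.9 | 66.0 |
| south-west | 3.00 | 5.3 | 68.6 |
| east | 0.250 | 26.0 | 18.1 |
| east | 0.417 | 22.9 | 27.6 |
| east | 0.667 | 18.6 | 39.2 |
| east | 1.00 | 13.2 | 47.8 |
| east | 2.00 | 8.8 | 59.4 |
| east | 3.00 | 4.1 | 61.5 |

(readings scatter by 1 percentage point)

- share of target in target plus isomer of the product at 6.0 s
- share of target in target plus isomer of the product at 2.5 h
- which of target and isomer of the product there is more of at 2.5 h

At 2.50 h the south-west run gives this carried share, S = target/(target + isomer), as 9.47%. The east run, taken halfway between its readings at 2.00 h and 3.00 h, gives 9.58%. The charges differ, yet each reading has a scatter of 1 percentage point, so I take S for the flask at 2.5 h, with more isomer than target. The time 6.0 s lies before any reading, so I say only that the early share is above the 66.8% read at 0.200 h.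

The forecast holds that the “two concentrations give the same shares over time”: 98% early, 9.5% late, isomer of the product ahead.

The flask gives 87.9% early, 10.2% late, and isomer of the product ahead, so the forecast parts from it on the early share, by 10 points.

    2 starting material → homo dimer (k = 0.0430 L mol⁻¹ min⁻¹)
    target ⇌ isomer of the product (K = 11.0, k = 0.0230 min⁻¹)
    starting material ⇌ target (K = 0.700, k = 0.0850 min⁻¹)
    isomer of the product ⇌ starting material (k = 0.00150 min⁻¹)

For the neighbour at 0.25 M I carry S over unchanged, which says 9.47%, and the neighbour itself gives 9.75% at 2.50 h. Its amounts do shift with the charge: target is 6.52% and isomer 60.3%, against 7.85% and 69.3% in the flask. Homo dimer, counted as two, holds 23.8% of the neighbour's charge, against 11.6% in the flask.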